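Readings and results stem from a simulated flask with constants of no real substance; the scatter is artificial.

Time is the axis to follow here. A single-handed catalyst meets a racemate and a reagent that starts undissolved, and you want the state of the flask at the two-hour mark.

| flask | left-handed substrate | right-handed substrate | solid reagent | protic impurity | free catalyst | remark | time |
|---|---|---|---|---|---|---|---|
| Friday's | 0.050 M | 0.050 M | 0.30 M | 0.020 M | 2 mM | run made earlier |  |
| Tuesday's | 0.20 M | 0.20 M | 0.30 M | 0.020 M | 2 mM | run made earlier |  |
| flask | 0.10 M | 0.10 M | 0.300 M | 0.0200 M | 2.0 mM |  | 2.0 h |

- Friday's (time / h: left-handed substrate / %, right-handed substrate / %, left-handed product / %): 0.333: 45.9, 49.8, 2.9; 0.833: 38.7, 49.9, 10.6; 1.50: 25.4, 49.6, 23.1; 2.50: 8.8, 48.5, 39.7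
- Tuesday's (time / h: left-handed substrate / %, right-handed substrate / %, left-handed product / %): 0.333: 48.5, 50.8, 0.7; 0.833: 46.7, 49.7, 2.9; 1.50: 42.1, 49.6, 7.7; 2.50: 35.2, 49.7, 14.5

(each reading ± 0.5 percentage points)

* part of the left-handed substrate and right-handed substrate charged together that has reacted at 2.0 h
* excess of left-handed product over right-handed product in the product at 2.0 h
* excess of right-handed substrate over left-handed substrate among what is left of the two at 2.0 h

- free catalyst is single-handed; left-handed substrate and right-handed substrate are mirror images of each other, charged as a racemate, each of them at the stated concentration
- given per volume of solution although it is solid: solid reagent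
- the earlier runs were read with a standard deviation of 0.5 percentage points
- at the start none of the solid reagent is in solution
- an excess is the difference of the two amounts in percent of their sum
- an excess is below zero if the other one leads

Read the left-handed product first. In Friday's run the left-handed substrate falls from 38.7% to 8.8% between 0.833 h and 2.50 h, yet the product keeps climbing along a nearly straight line, and Tuesday's run looks the same after its lag. So freeze the catalyst's output and count it. Midway between their last two readings, which is 2.0 h, Friday's run holds 31.4 mM of left-handed product and Tuesday's run 44.4 mM. Divide each by the catalyst charged: this count, 15.7 for Friday's run and 22.2 for Tuesday's, is the turnovers per catalyst at two hours, a turnover number.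

These two runs are your extreme versions of the flask. I expect the flask's count to lie between them, since Tuesday's run, with its greater loading, has the higher count. The flask's loading is 2.00 times Friday's, and Tuesday's is 2.00 times the flask's, so I take the geometric middle, 18.7 turnovers. That is 18.7% of the charge as left-handed product alone.

The forecast, counting all substrate consumed, says 20%, 95% and 24%, adding “Roughly 1.5 mM more left-handed substrate is missing, probably held on the 2 mM catalyst”.

The flask gives 20.8%, 95.6% and 25.0%, all three within the forecast's margins.

    coupling partner + protic impurity → quenched reagent (k = 263 /M/h)
    free catalyst → spent catalyst (k = 0.187 /h)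
    coupling partner + catalyst intermediate B → free catalyst + right-handed product (k = 77.6 /M/h)
    coupling partner + catalyst intermediate A → free catalyst + left-handed product (k = 339 /M/h)
    solid reagent ⇌ coupling partner, rate k5*(cs5 - [coupling partner]) while solid is left; crystals form when [coupling partner] > cs5 (solubility = 0.0650 M, k = 1.93 /h)
    free catalyst + right-handed substrate ⇌ catalyst intermediate B (K = 7.22 /M, k = 21400 /M/h)
    free catalyst + left-handed substrate ⇌ catalyst intermediate A (K = 193 /M, k = 2650 /M/h)

The flask's 19.6% of left-handed product is 19.6 turnovers per catalyst, between Friday's and Tuesday's counts. With a quarter of the catalyst, the neighbouring flask reaches 5.71%, which is 22.8 turnovers. Nearly all of these turnovers give left-handed product in the flask, mainly because catalyst intermediate B runs back to free catalyst and right-handed substrate: in the run with that reverse step taken away, the excess of left-handed product is −86.4% instead of 95.6%.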